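**Retrosynthetic overview**
1. Target 15 ⇐ N‑methylation of acetamide 14 ⇐ one‑carbon (Hofmann‑type) degradation of the spare CH2CH2CN arm of nitrile 11.
2. Nitrile 11 ⇐ key step: enantioselective, desymmetrising [2+2+2] of the prochiral alkyne‑dinitrile 9 with acetylene. The pyridine and the cyclohexane ring form together, and the quaternary centre is set by which of two enantiotopic 2‑cyanoethyl arms enters the ring.
3. Alkyne‑dinitrile 9 ⇐ SN1 propargylation of the symmetric tertiary benzylic carbinol 7.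
4. Carbinol 7 ⇐ aryl Grignard + 1,3‑dichloroacetone, then two epoxide openings by LiCH2CN.
5. Ring order: arene bought; carbocycle and pyridine together in step 4.

Assumption: the sense of induction of the Rh/bisphosphine catalyst in step 4 cannot be predicted; the first run settles which enantiomer of Segphos is used.
Note: the target is (R). The descriptor is S for 11 and 12 and R for 13–15 only because the side chain overtakes C5 in CIP priority once it carries N; the spatial arrangement does not change.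

**Step 1**
Reactants: 1 4‑bromo‑1,2‑dimethoxybenzene; 2 1,3‑dichloroacetone
Product: 4 1,3‑dichloro‑2‑(3,4‑dimethoxyphenyl)propan‑2‑ol, via (3,4‑dimethoxyphenyl)magnesium bromide 3 (not isolated)
Conditions: Mg, THF, 40 °C; then 2, −78 → 0 °C; aq. NH4Cl
Reagents that add atoms: none
Why: Grignard addition to the ketone of 1,3‑dichloroacetone at low temperature outruns enolisation and chloride displacement (the fluconazole‑type carbinol synthesis); no stereocentre is formed.

**Step 2**
Reactants: 4 1,3‑dichloro‑2‑(3,4‑dimethoxyphenyl)propan‑2‑ol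
Product: 7 4‑(3,4‑dimethoxyphenyl)‑4‑hydroxyheptanedinitrile, via 2‑(chloromethyl)‑2‑(3,4‑dimethoxyphenyl)oxirane 5 (not isolated), via 3‑[2‑(3,4‑dimethoxyphenyl)oxiran‑2‑yl]propanenitrile 6 (not isolated)
Conditions: MeCN/n‑BuLi (4.5 equiv each), THF, −78 °C; add 4; → 0 °C; aq. NH4Cl
Reagents that add atoms: acetonitrile (as cyanomethyllithium), CC#N
Why: The alkoxide closes to an epoxide (intramolecular Williamson), LiCH2CN opens it at the CH2 terminus (SN2 epoxide opening), and the sequence repeats on the second CH2Cl arm, giving an achiral carbinol with two identical arms.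

**Step 3**
Reactants: 7 4‑(3,4‑dimethoxyphenyl)‑4‑hydroxyheptanedinitrile
Product: 9 4‑(3,4‑dimethoxyphenyl)‑4‑(prop‑2‑yn‑1‑yl)heptanedinitrile, via bis(2‑cyanoethyl)(3,4‑dimethoxyphenyl)methylium 8 (not isolated)
Conditions: CH2=C=CHSnBu3 (1.5 equiv), BF3·OEt2 (2 equiv), CH2Cl2, −78 → −20 °C
Reagents that add atoms: allenyltributylstannane, C=C=C[Sn](CCCC)(CCCC)CCCC
Why: Lewis‑acid ionisation gives a tertiary benzylic cation stabilised by the dimethoxyaryl ring, which the allenylstannane traps at its CH2 terminus (SE2′, Hosomi–Sakurai‑type SN1 propargylation) to build the still prochiral quaternary carbon.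

**Step 4 (key step)**
Reactants: 9 4‑(3,4‑dimethoxyphenyl)‑4‑(prop‑2‑yn‑1‑yl)heptanedinitrile; 10 acetylene
Product: 11 3‑[(6S)‑6‑(3,4‑dimethoxyphenyl)‑5,6,7,8‑tetrahydroquinolin‑6‑yl]propanenitrile
Conditions: [Rh(cod)2]BF4 (5 mol %), Segphos (5 mol %, of the handedness that delivers 11), H2 pre‑activation; HC≡CH (1 atm, slow stream), (CH2Cl)2, 0.02 M, 40 °C
Reagents that add atoms: none
Why: Proposed new method: cationic Rh(I) couples the propargyl alkyne with acetylene to a rhodacyclopentadiene, one pendant nitrile inserts intramolecularly (Thorpe–Ingold‑assisted closure of the six‑membered carbocycle) and reductive elimination gives the pyridine, and because the two 2‑cyanoethyl arms of 9 are enantiotopic the chiral bisphosphine chooses one of them in the nitrile‑insertion step and thereby sets the quaternary centre; the closest known reaction types are the Co‑catalysed cocyclisation of 6‑heptynenitriles with alkynes to 5,6,7,8‑tetrahydroquinolines and Rh/biaryl‑bisphosphine enantioselective desymmetrising [2+2+2] cycloadditions.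

**Step 5**
Reactants: 11 3‑[(6S)‑6‑(3,4‑dimethoxyphenyl)‑5,6,7,8‑tetrahydroquinolin‑6‑yl]propanenitrile
Product: 12 3‑[(6S)‑6‑(3,4‑dimethoxyphenyl)‑5,6,7,8‑tetrahydroquinolin‑6‑yl]propanamide
Conditions: [PtH(PMe2OH)(PMe2O)2H] (2 mol %), EtOH/H2O, 80 °C
Reagents that add atoms: water, O
Why: Ghaffar–Parkins platinum‑catalysed nitrile hydration stops cleanly at the primary amide under neutral conditions and leaves the pyridine, the aryl ethers and the quaternary centre untouched.

**Step 6**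
Reactants: 12 3‑[(6S)‑6‑(3,4‑dimethoxyphenyl)‑5,6,7,8‑tetrahydroquinolin‑6‑yl]propanamide
Product: 14 N‑{2‑[(6R)‑6‑(3,4‑dimethoxyphenyl)‑5,6,7,8‑tetrahydroquinolin‑6‑yl]ethyl}acetamide, via (6R)‑6‑(3,4‑dimethoxyphenyl)‑6‑(2‑isocyanatoethyl)‑5,6,7,8‑tetrahydroquinoline 13 (not isolated)
Conditions: Pb(OAc)4 (1.1 equiv), AcOH, 50 → 80 °C
Reagents that add atoms: acetic acid, CC(=O)O
Why: Oxidative Hofmann‑type rearrangement (Baumgarten conditions) gives the isocyanate, which adds acetic acid and loses CO2 from the mixed anhydride to give the acetamide directly, with the migrating CH2 remote from the stereocentre.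

**Step 7**
Reactants: 14 N‑{2‑[(6R)‑6‑(3,4‑dimethoxyphenyl)‑5,6,7,8‑tetrahydroquinolin‑6‑yl]ethyl}acetamide
Product: 15 N‑{2‑[(6R)‑6‑(3,4‑dimethoxyphenyl)‑5,6,7,8‑tetrahydroquinolin‑6‑yl]ethyl}‑N‑methylacetamide
Conditions: NaH (1.1 equiv), THF/DMF, 0 °C; MeI (1.05 equiv), 0 °C → rt
Reagents that add atoms: iodomethane, CI
Why: N‑alkylation of the sodium amidate with limiting MeI is much faster than quaternisation of the neutral pyridine, and the quaternary stereocentre cannot epimerise.

**Compound list**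
1 | 4‑bromo‑1,2‑dimethoxybenzene | COc1ccc(Br)cc1OC | starting material
2 | 1,3‑dichloroacetone | ClCC(=O)CCl | starting material
3 | (3,4‑dimethoxyphenyl)magnesium bromide | COc1ccc([Mg]Br)cc1OC | intermediate
4 | 1,3‑dichloro‑2‑(3,4‑dimethoxyphenyl)propan‑2‑ol | COc1ccc(C(O)(CCl)CCl)cc1OC | intermediate
5 | 2‑(chloromethyl)‑2‑(3,4‑dimethoxyphenyl)oxirane (racemic) | COc1ccc(C2(CCl)CO2)cc1OC | intermediate
6 | 3‑[2‑(3,4‑dimethoxyphenyl)oxiran‑2‑yl]propanenitrile (racemic) | COc1ccc(C2(CCC#N)CO2)cc1OC | intermediate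
7 | 4‑(3,4‑dimethoxyphenyl)‑4‑hydroxyheptanedinitrile | COc1ccc(C(O)(CCC#N)CCC#N)cc1OC | intermediate
8 | bis(2‑cyanoethyl)(3,4‑dimethoxyphenyl)methylium | COc1ccc([C+](CCC#N)CCC#N)cc1OC | intermediate
9 | 4‑(3,4‑dimethoxyphenyl)‑4‑(prop‑2‑yn‑1‑yl)heptanedinitrile | COc1ccc(C(CC#C)(CCC#N)CCC#N)cc1OC | intermediate
10 | acetylene | C#C | starting material
11 | 3‑[(6S)‑6‑(3,4‑dimethoxyphenyl)‑5,6,7,8‑tetrahydroquinolin‑6‑yl]propanenitrile | COc1ccc([C@]2(CCC#N)CCc3ncccc3C2)cc1OC | intermediate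
12 | 3‑[(6S)‑6‑(3,4‑dimethoxyphenyl)‑5,6,7,8‑tetrahydroquinolin‑6‑yl]propanamide | COc1ccc([C@]2(CCC(N)=O)CCc3ncccc3C2)cc1OC | intermediate
13 | (6R)‑6‑(3,4‑dimethoxyphenyl)‑6‑(2‑isocyanatoethyl)‑5,6,7,8‑tetrahydroquinoline | COc1ccc([C@]2(CCN=C=O)CCc3ncccc3C2)cc1OC | intermediate
14 | N‑{2‑[(6R)‑6‑(3,4‑dimethoxyphenyl)‑5,6,7,8‑tetrahydroquinolin‑6‑yl]ethyl}acetamide | COc1ccc([C@]2(CCNC(C)=O)CCc3ncccc3C2)cc1OC | intermediate
15 | N‑{2‑[(6R)‑6‑(3,4‑dimethoxyphenyl)‑5,6,7,8‑tetrahydroquinolin‑6‑yl]ethyl}‑N‑methylacetamide | COc1ccc([C@]2(CCN(C)C(C)=O)CCc3ncccc3C2)cc1OC | target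

**Total step count:** 7
**Longest linear sequence:** 7

**Steps most likely to fail, with fallbacks**

Step 4 (enantioselective desymmetrising [2+2+2]; both the ee and the competition with acetylene trimerisation or arene formation are uncertain). The fallback sets out from 9 and gives up catalyst control of the stereocentre in favour of resolution. A Vollhardt cocyclisation with CpCo(CO)2 (10 mol %), bis(trimethylsilyl)acetylene as co‑solvent, xylene, reflux, hν uses an alkyne that cannot self‑trimerise or react with the spare nitrile. It gives racemic 3‑[6‑(3,4‑dimethoxyphenyl)‑2,3‑bis(trimethylsilyl)‑5,6,7,8‑tetrahydroquinolin‑6‑yl]propanenitrile F1. TBAF in wet THF/DMSO at 80 °C removes both silyl groups to give racemic 3‑[6‑(3,4‑dimethoxyphenyl)‑5,6,7,8‑tetrahydroquinolin‑6‑yl]propanenitrile F2. Preparative chiral SFC (or crystallisation of a dibenzoyl‑tartrate salt of the basic pyridine) then separates the wanted (S)‑nitrile from 3‑[(6R)‑6‑(3,4‑dimethoxyphenyl)‑5,6,7,8‑tetrahydroquinolin‑6‑yl]propanenitrile F3, and the route is rejoined at 11.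

Step 3 (SN1 propargylation; the cation may eliminate to the styrene and oligomerise, or the stannane may be protodestannylated). The fallback sets out from 7 and separates C–C bond formation from alkyne installation. A Mukaiyama‑type SN1 alkylation with trimethyl(vinyloxy)silane (cat. Bi(OTf)3, CH2Cl2, −40 °C) uses an acid‑stable silyl enol ether as the π‑nucleophile and gives 4‑(3,4‑dimethoxyphenyl)‑4‑(2‑oxoethyl)heptanedinitrile F4. Seyferth–Gilbert homologation with the Ohira–Bestmann reagent (K2CO3, MeOH, rt) converts the CH2CHO arm into the CH2C≡CH arm, and the route is rejoined at 9.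

Step 6 (Hofmann‑type rearrangement with acetic acid trapping; acylurea formation or oxidation of the electron‑rich arene could lower the yield). The fallback sets out from 12 and takes the N‑methyl carbon from a carbamate instead of from MeI. Hofmann rearrangement with PhI(OAc)2, KOH, MeOH, 0 °C → rt gives methyl N‑{2‑[(6R)‑6‑(3,4‑dimethoxyphenyl)‑5,6,7,8‑tetrahydroquinolin‑6‑yl]ethyl}carbamate F5. LiAlH4 in THF at reflux reduces the carbamate to 2‑[(6R)‑6‑(3,4‑dimethoxyphenyl)‑5,6,7,8‑tetrahydroquinolin‑6‑yl]‑N‑methylethanamine F6. Ac2O, Et3N, CH2Cl2 then acetylates the amine, so steps 6 and 7 are both bypassed and the route is rejoined at 15.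

**Further compounds**
F1 | step 4 | racemic 3‑[6‑(3,4‑dimethoxyphenyl)‑2,3‑bis(trimethylsilyl)‑5,6,7,8‑tetrahydroquinolin‑6‑yl]propanenitrile | COc1ccc(C2(CCC#N)CCc3nc([Si](C)(C)C)c([Si](C)(C)C)cc3C2)cc1OC
F2 | step 4 | racemic 3‑[6‑(3,4‑dimethoxyphenyl)‑5,6,7,8‑tetrahydroquinolin‑6‑yl]propanenitrile | COc1ccc(C2(CCC#N)CCc3ncccc3C2)cc1OC
F3 | step 4 | 3‑[(6R)‑6‑(3,4‑dimethoxyphenyl)‑5,6,7,8‑tetrahydroquinolin‑6‑yl]propanenitrile | COc1ccc([C@@]2(CCC#N)CCc3ncccc3C2)cc1OC
F4 | step 3 | 4‑(3,4‑dimethoxyphenyl)‑4‑(2‑oxoethyl)heptanedinitrile | COc1ccc(C(CC=O)(CCC#N)CCC#N)cc1OC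
F5 | step 6 | methyl N‑{2‑[(6R)‑6‑(3,4‑dimethoxyphenyl)‑5,6,7,8‑tetrahydroquinolin‑6‑yl]ethyl}carbamate | COc1ccc([C@]2(CCNC(=O)OC)CCc3ncccc3C2)cc1OC
F6 | step 6 | 2‑[(6R)‑6‑(3,4‑dimethoxyphenyl)‑5,6,7,8‑tetrahydroquinolin‑6‑yl]‑N‑methylethanamine | COc1ccc([C@]2(CCNC)CCc3ncccc3C2)cc1OC
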